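**Plan**

1. Cuts: the two chain double bonds C10=C11 and C10'=C11' (Wittig). This leaves a C12 tetraenedial, itself cut at C15–C15' into a dienylstannane and the dienyl iodide made from it, and one C14 allylic phosphonium salt per ring end.
2. Ring A (the 2,6,6-trimethylcyclohex-2-enylidene end, C1'–C6') is cut at its CH2–CH2 bond C2'–C3' and at the central diene bond C5'–C6'. This leads back to a neopentyl bromide that carries an enyne, and to a (Z)-3-bromobut-2-enyl carbonate.
3. Feature used: in ring A the quaternary carbon C1' sits between C2' and the alkylidene carbon C6'. A C2' alkylzinc therefore has no β-hydrogen and can undergo allyl–alkyl coupling to C3'; C6', as an alkyne carbon, lies 6-exo to the bromoalkene carbon C5'. One palladium catalyst makes both bonds and closes the ring.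
4. Forward order: the side chain C7'–C10' is attached to the alkyne first and ring A closes in step 7. Ring B comes from 2,2-dimethylcyclohexanone and is extended by alkynylation. The central C12 unit is joined at C15–C15' by a Stille coupling, and the chain is completed by two Wittig reactions on the dialdehyde.
5. Stereochemistry: C5 (S) from RAMP-hydrazone methylation; C6'=C7' from syn-carbopalladation; C8'=C9' from carboalumination; the central tetraene from the E enynol, hydrostannation and stereoretentive coupling. The remaining double bonds are the thermodynamic E isomers and are settled by a final iodine equilibration.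

Key step: step 7

Remark: carotenoid locants are used (ring B with the stereocentre carries C1–C6, the chain runs C7–C15 and C15'–C7', ring A carries C1'–C6'); both exocyclic double bonds of the target are taken to be the thermodynamically preferred geometries.

**Route**

Step 1
Reactants: 1 3-bromo-2,2-dimethylpropan-1-ol
Product: 2 3-bromo-2,2-dimethylpropanal
Conditions: TEMPO (10 mol %), PhI(OAc)2, CH2Cl2, 25 °C
Reagents that add atoms: none
Why: TEMPO/PhI(OAc)2 oxidation of a primary alcohol stops at the aldehyde, which is non-enolisable and carries an inert neopentyl bromide.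

Step 2
Reactants: 2 3-bromo-2,2-dimethylpropanal
Product: 3 4-bromo-3,3-dimethylbut-1-yne
Conditions: dimethyl (1-diazo-2-oxopropyl)phosphonate, K2CO3, MeOH, 0 → 25 °C
Reagents that add atoms: dimethyl (1-diazo-2-oxopropyl)phosphonate, CC(=O)C(=[N+]=[N-])P(=O)(OC)OC
Why: Seyferth–Gilbert homologation in its Ohira–Bestmann form converts a non-enolisable aldehyde into the terminal alkyne under conditions that leave the neopentyl bromide alone.

Step 3
Reactants: 4 tert-butyl(dimethyl)(prop-2-yn-1-yloxy)silane
Product: 6 tert-butyl{[(2E)-3-iodo-2-methylprop-2-en-1-yl]oxy}dimethylsilane, via alkenylalane 5 (not isolated)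
Conditions: AlMe3, Cp2ZrCl2 (20 mol %), CH2Cl2, 0 → 25 °C; then I2, THF, −30 °C
Reagents that add atoms: trimethylaluminium, C[Al](C)C; iodine, II
Why: Negishi zirconium-catalysed carboalumination adds methyl and aluminium syn across the alkyne with methyl on the internal carbon, and iodinolysis with retention should give the E iodide.

Step 4
Reactants: 3 4-bromo-3,3-dimethylbut-1-yne; 6 tert-butyl{[(2E)-3-iodo-2-methylprop-2-en-1-yl]oxy}dimethylsilane
Product: 7 {[(2E)-7-bromo-2,6,6-trimethylhept-2-en-4-yn-1-yl]oxy}(tert-butyl)dimethylsilane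
Conditions: PdCl2(PPh3)2 (3 mol %), CuI (5 mol %), Et3N, THF, 25 °C
Reagents that add atoms: none
Why: Sonogashira coupling of the terminal alkyne with the vinyl iodide keeps the E geometry and does not touch the neopentyl C–Br bond.

Step 5
Reactants: 8 but-2-yn-1-ol
Product: 10 (2Z)-3-bromobut-2-en-1-ol, via alkenylaluminate 9 (not isolated)
Conditions: NaAlH2(OCH2CH2OMe)2, THF, 0 → 25 °C; then NBS, −78 °C
Reagents that add atoms: N-bromosuccinimide, O=C1CCC(=O)N1Br
Why: Hydroxyl-directed trans-hydroalumination places aluminium on C3 in a five-membered aluminate, and bromination with retention should give the Z bromoalkene.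

Step 6
Reactants: 10 (2Z)-3-bromobut-2-en-1-ol
Product: 11 (2Z)-3-bromobut-2-en-1-yl methyl carbonate
Conditions: ClCO2Me, pyridine, CH2Cl2, 0 °C
Reagents that add atoms: methyl chloroformate, COC(=O)Cl
Why: Acylation of the primary allylic alcohol gives the carbonate that palladium can ionise.

Step 7
Reactants: 7 {[(2E)-7-bromo-2,6,6-trimethylhept-2-en-4-yn-1-yl]oxy}(tert-butyl)dimethylsilane; 11 (2Z)-3-bromobut-2-en-1-yl methyl carbonate
Product: 14 tert-butyl(dimethyl){[(2E,4E)-2-methyl-4-(2,6,6-trimethylcyclohex-2-en-1-ylidene)but-2-en-1-yl]oxy}silane, via alkylzinc bromide 12 (not isolated), via bromodienyne 13 (not isolated)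
Conditions: Mg, LiCl, ZnBr2, THF, 25 °C; then 11, Pd(PPh3)4 (5 mol %), THF–NMP, 0 → 25 °C; then HCO2Na, DMF, 70 °C
Reagents that add atoms: none
Why: Proposed new method: magnesium insertion in the presence of ZnBr2 gives alkylzinc 12; zerovalent palladium ionises carbonate 11 to a 1-bromo-1-methyl-π-allyl complex, and transmetalation followed by C(sp3)–C(sp3) reductive elimination at the unsubstituted allyl terminus forms the C2'–C3' bond of 13, which should be clean because C2' has no β-hydrogen next to the quaternary C1'. On warming with formate the same catalyst inserts into the vinylic C5'–Br bond of 13, adds across the alkyne by syn-carbopalladation to form the C5'–C6' bond, and the dienylpalladium bromide is reduced by formate to the C7'–H bond. The closest known reaction types are the palladium-catalysed Negishi-type coupling of alkylzinc halides with allylic electrophiles and the formate-terminated intramolecular alkyne carbopalladation of alkenyl bromides (reductive Heck-type cyclisation), which are here run as one relay on a bromoallyl carbonate that serves as a two-point linchpin. Ring A closes in the 6-exo-dig mode. No stereocentre is formed; syn addition puts the new hydrogen on C7' cis to C5' and therefore the chain carbon C8' cis to C1', and the ring double bond C4'=C5' keeps the Z geometry of 11. The step needs chemoselectivity for the allylic carbonate over the vinyl bromide in the first coupling, which the much faster ionisation at 0–25 °C and the late addition of formate should secure, and exo over endo insertion, which the six-membered ring size secures.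

Step 8
Reactants: 14 tert-butyl(dimethyl){[(2E,4E)-2-methyl-4-(2,6,6-trimethylcyclohex-2-en-1-ylidene)but-2-en-1-yl]oxy}silane
Product: 15 [(2E,4E)-2-methyl-4-(2,6,6-trimethylcyclohex-2-en-1-ylidene)but-2-en-1-yl]triphenylphosphonium bromide
Conditions: PPh3·HBr, MeOH, 0 → 25 °C
Reagents that add atoms: triphenylphosphonium bromide, [Br-].[PH+](c1ccccc1)(c1ccccc1)c1ccccc1
Why: Acidic methanolysis frees the allylic alcohol, which HBr ionises to a delocalised allylic cation that triphenylphosphine captures at the primary terminus (SN1-type phosphonium salt formation); the E,E geometry set earlier is also the thermodynamic one.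

Step 9
Reactants: 16 2,2-dimethylcyclohexan-1-one; 17 (2R)-1-amino-2-(methoxymethyl)pyrrolidine (RAMP)
Product: 18 (1E)-N-[(2R)-2-(methoxymethyl)pyrrolidin-1-yl]-2,2-dimethylcyclohexan-1-imine
Conditions: TsOH (cat.), cyclohexane, reflux, water separator
Reagents that add atoms: none
Why: Condensation of the ketone with the chiral hydrazine gives the RAMP hydrazone with the amino group anti to the quaternary carbon.

Step 10
Reactants: 18 (1E)-N-[(2R)-2-(methoxymethyl)pyrrolidin-1-yl]-2,2-dimethylcyclohexan-1-imine
Product: 20 (1E,6S)-N-[(2R)-2-(methoxymethyl)pyrrolidin-1-yl]-2,2,6-trimethylcyclohexan-1-imine, via lithium azaenolate 19 (not isolated)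
Conditions: LiN(iPr)2, THF, 0 °C; then MeI, −95 → −78 °C
Reagents that add atoms: iodomethane, CI
Why: RAMP-hydrazone alkylation: deprotonation at the only enolisable α-carbon gives a chelated azaenolate that iodomethane attacks on the face not shielded by the methoxymethyl arm, which should set C5 as S (the sense opposite to that of SAMP).

Step 11
Reactants: 20 (1E,6S)-N-[(2R)-2-(methoxymethyl)pyrrolidin-1-yl]-2,2,6-trimethylcyclohexan-1-imine
Product: 21 (6S)-2,2,6-trimethylcyclohexan-1-one
Conditions: saturated aqueous oxalic acid, Et2O, 25 °C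
Reagents that add atoms: water, O
Why: Mild acidic hydrolysis of the hydrazone regenerates the ketone without epimerising the α-stereocentre and returns the auxiliary.

Step 12
Reactants: 22 2-methylbut-1-en-3-yne; 21 (6S)-2,2,6-trimethylcyclohexan-1-one
Product: 24 (6S)-2,2,6-trimethyl-1-(3-methylbut-3-en-1-yn-1-yl)cyclohexan-1-ol, via lithium acetylide 23 (not isolated)
Conditions: n-BuLi, THF, −78 °C; then 21, −78 → 0 °C
Reagents that add atoms: none
Why: Alkynylation by 1,2-addition of a lithium acetylide, which should add to the hindered ketone faster than it enolises it at low temperature; the new carbinol centre (both epimers) is destroyed later.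

Step 13
Reactants: 24 (6S)-2,2,6-trimethyl-1-(3-methylbut-3-en-1-yn-1-yl)cyclohexan-1-ol
Product: 25 (6S)-2,2,6-trimethyl-1-[(1E)-3-methylbuta-1,3-dien-1-yl]cyclohexan-1-ol
Conditions: LiAlH4, THF, 65 °C
Reagents that add atoms: none
Why: Hydroxyl-directed trans-hydroalumination of the propargylic alcohol should give the E dienyl carbinol.

Step 14
Reactants: 25 (6S)-2,2,6-trimethyl-1-[(1E)-3-methylbuta-1,3-dien-1-yl]cyclohexan-1-ol
Product: 26 {(2E,4E)-2-methyl-4-[(6S)-2,2,6-trimethylcyclohexylidene]but-2-en-1-yl}triphenylphosphonium bromide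
Conditions: PPh3·HBr, CH2Cl2–MeOH, −20 → 0 °C
Reagents that add atoms: triphenylphosphonium bromide, [Br-].[PH+](c1ccccc1)(c1ccccc1)c1ccccc1
Why: Ionisation of the tertiary dienyl carbinol gives a pentadienyl cation that triphenylphosphine captures at its primary terminus (phosphonium salt formation with allylic transposition), which moves the double bonds into the retro positions; the chain should settle cis to the CH(CH3) carbon, whose methyl group can turn axial.

Step 15
Reactants: 27 (2E)-3-methylpent-2-en-4-yn-1-ol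
Product: 28 (2E,4E)-3-methyl-5-(tributylstannyl)penta-2,4-dien-1-ol
Conditions: Bu3SnH, PdCl2(PPh3)2 (2 mol %), THF, 0 °C
Reagents that add atoms: tributylstannane, CCCC[SnH](CCCC)CCCC
Why: Palladium-catalysed syn-hydrostannation of the terminal alkyne puts tin on the terminal carbon and should give the E,E dienylstannane.

Step 16
Reactants: 28 (2E,4E)-3-methyl-5-(tributylstannyl)penta-2,4-dien-1-ol
Product: 29 (2E,4E)-5-iodo-3-methylpenta-2,4-dien-1-ol
Conditions: I2, CH2Cl2, 0 °C (carried out on one half of 28)
Reagents that add atoms: iodine, II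
Why: Iododestannylation replaces tin by iodine at the same carbon with retention of the E geometry and leaves the allylic alcohol untouched.

Step 17
Reactants: 28 (2E,4E)-3-methyl-5-(tributylstannyl)penta-2,4-dien-1-ol; 29 (2E,4E)-5-iodo-3-methylpenta-2,4-dien-1-ol
Product: 30 (2E,4E,6E,8E)-3,8-dimethyldeca-2,4,6,8-tetraene-1,10-diol
Conditions: Pd2(dba)3 (2.5 mol %), AsPh3 (20 mol %), NMP, 25 °C
Reagents that add atoms: none
Why: Stille coupling of the dienylstannane with the dienyl iodide forms the C15–C15' bond with retention of both double-bond geometries and tolerates the free hydroxyl groups.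

Step 18
Reactants: 30 (2E,4E,6E,8E)-3,8-dimethyldeca-2,4,6,8-tetraene-1,10-diol
Product: 31 (2E,4E,6E,8E)-3,8-dimethyldeca-2,4,6,8-tetraenedial
Conditions: MnO2, CH2Cl2, 25 °C
Reagents that add atoms: none
Why: MnO2 oxidation of both allylic alcohols gives the conjugated dialdehyde.

Step 19
Reactants: 15 [(2E,4E)-2-methyl-4-(2,6,6-trimethylcyclohex-2-en-1-ylidene)but-2-en-1-yl]triphenylphosphonium bromide; 31 (2E,4E,6E,8E)-3,8-dimethyldeca-2,4,6,8-tetraenedial
Product: 33 (2E,4E,6E,8E,10E,12E,14E)-3,8,12-trimethyl-14-(2,6,6-trimethylcyclohex-2-en-1-ylidene)tetradeca-2,4,6,8,10,12-hexaenal, via ring A ylide 32 (not isolated)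
Conditions: NaN(SiMe3)2, THF, −78 °C; then addition to 31 (3 equiv), −78 → 0 °C
Reagents that add atoms: none
Why: Wittig reaction of the semi-stabilised allylic ylide with an excess of the symmetrical dialdehyde should give the mono-olefination product, mainly with an E double bond at C10'=C11'.

Step 20
Reactants: 26 {(2E,4E)-2-methyl-4-[(6S)-2,2,6-trimethylcyclohexylidene]but-2-en-1-yl}triphenylphosphonium bromide; 33 (2E,4E,6E,8E,10E,12E,14E)-3,8,12-trimethyl-14-(2,6,6-trimethylcyclohex-2-en-1-ylidene)tetradeca-2,4,6,8,10,12-hexaenal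
Product: 36 (5S,6E,6'E)-4',5-retro-β,β-carotene (all-E), via ring B ylide 34 (not isolated), via 10Z isomer 35 (not isolated)
Conditions: NaN(SiMe3)2, THF, −78 °C; then 33, −78 → 25 °C; then I2 (1 mol %), heptane, 25 °C, daylight
Reagents that add atoms: none
Why: A second Wittig reaction joins the halves at C10=C11, and iodine-catalysed equilibration should convert the Z isomer at the new double bond (and any Z isomers next to it) into the all-E polyene, the thermodynamic isomer, without touching the sp3 stereocentre C5.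

**Compound list**

1 | 3-bromo-2,2-dimethylpropan-1-ol | OCC(C)(C)CBr | starting material
2 | 3-bromo-2,2-dimethylpropanal | O=CC(C)(C)CBr | intermediate
3 | 4-bromo-3,3-dimethylbut-1-yne | C#CC(C)(C)CBr | intermediate
4 | tert-butyl(dimethyl)(prop-2-yn-1-yloxy)silane | C#CCO[Si](C)(C)C(C)(C)C | starting material
5 | alkenylalane, {(1E)-3-[tert-butyl(dimethyl)silyl]oxy-2-methylprop-1-en-1-yl}dimethylalumane | C[Al](C)/C=C(C)/CO[Si](C)(C)C(C)(C)C | intermediate
6 | tert-butyl{[(2E)-3-iodo-2-methylprop-2-en-1-yl]oxy}dimethylsilane | I/C=C(C)/CO[Si](C)(C)C(C)(C)C | intermediate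
7 | {[(2E)-7-bromo-2,6,6-trimethylhept-2-en-4-yn-1-yl]oxy}(tert-butyl)dimethylsilane | BrCC(C)(C)C#C/C=C(C)/CO[Si](C)(C)C(C)(C)C | intermediate
8 | but-2-yn-1-ol | CC#CCO | starting material
9 | alkenylaluminate, sodium 2,2-bis(2-methoxyethoxy)-3-methyl-2,5-dihydro-1,2-oxaalumol-2-uide | [Na+].COCCO[Al-]1(OCCOC)OCC=C1C | intermediate
10 | (2Z)-3-bromobut-2-en-1-ol | C/C(Br)=C/CO | intermediate
11 | (2Z)-3-bromobut-2-en-1-yl methyl carbonate | C/C(Br)=C/COC(=O)OC | intermediate
12 | alkylzinc bromide, bromo[(5E)-7-{[tert-butyl(dimethyl)silyl]oxy}-2,2,6-trimethylhept-5-en-3-yn-1-yl]zinc | Br[Zn]CC(C)(C)C#C/C=C(C)/CO[Si](C)(C)C(C)(C)C | intermediate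
13 | bromodienyne, {[(2E,9Z)-10-bromo-2,6,6-trimethylundeca-2,9-dien-4-yn-1-yl]oxy}(tert-butyl)dimethylsilane | C/C(Br)=C/CCC(C)(C)C#C/C=C(C)/CO[Si](C)(C)C(C)(C)C | intermediate
14 | tert-butyl(dimethyl){[(2E,4E)-2-methyl-4-(2,6,6-trimethylcyclohex-2-en-1-ylidene)but-2-en-1-yl]oxy}silane | CC1=CCCC(C)(C)\C1=C/C=C(C)/CO[Si](C)(C)C(C)(C)C | intermediate
15 | [(2E,4E)-2-methyl-4-(2,6,6-trimethylcyclohex-2-en-1-ylidene)but-2-en-1-yl]triphenylphosphonium bromide | CC1=CCCC(C)(C)\C1=C/C=C(C)/C[P+](c1ccccc1)(c1ccccc1)c1ccccc1.[Br-] | intermediate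
16 | 2,2-dimethylcyclohexan-1-one | CC1(C)CCCCC1=O | starting material
17 | (2R)-1-amino-2-(methoxymethyl)pyrrolidine (RAMP) | COC[C@H]1CCCN1N | starting material
18 | (1E)-N-[(2R)-2-(methoxymethyl)pyrrolidin-1-yl]-2,2-dimethylcyclohexan-1-imine | COC[C@H]1CCCN1/N=C1\CCCCC1(C)C | intermediate
19 | lithium azaenolate of 18 | COC[C@H]1CCCN1N([Li])C1=CCCCC1(C)C | intermediate
20 | (1E,6S)-N-[(2R)-2-(methoxymethyl)pyrrolidin-1-yl]-2,2,6-trimethylcyclohexan-1-imine | COC[C@H]1CCCN1/N=C1\[C@@H](C)CCCC1(C)C | intermediate
21 | (6S)-2,2,6-trimethylcyclohexan-1-one | O=C1[C@@H](C)CCCC1(C)C | intermediate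
22 | 2-methylbut-1-en-3-yne | C=C(C)C#C | starting material
23 | lithium acetylide, (3-methylbut-3-en-1-yn-1-yl)lithium | [Li]C#CC(C)=C | intermediate
24 | (6S)-2,2,6-trimethyl-1-(3-methylbut-3-en-1-yn-1-yl)cyclohexan-1-ol (both C1 epimers) | C=C(C)C#CC1(O)[C@@H](C)CCCC1(C)C | intermediate
25 | (6S)-2,2,6-trimethyl-1-[(1E)-3-methylbuta-1,3-dien-1-yl]cyclohexan-1-ol (both C1 epimers) | C=C(C)/C=C/C1(O)[C@@H](C)CCCC1(C)C | intermediate
26 | {(2E,4E)-2-methyl-4-[(6S)-2,2,6-trimethylcyclohexylidene]but-2-en-1-yl}triphenylphosphonium bromide | [Br-].C(/C(C)=C/C=C1\[C@@H](C)CCCC1(C)C)[P+](c1ccccc1)(c1ccccc1)c1ccccc1 | intermediate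
27 | (2E)-3-methylpent-2-en-4-yn-1-ol | C#C/C(C)=C/CO | starting material
28 | (2E,4E)-3-methyl-5-(tributylstannyl)penta-2,4-dien-1-ol | CCCC[Sn](CCCC)(CCCC)/C=C/C(C)=C/CO | intermediate
29 | (2E,4E)-5-iodo-3-methylpenta-2,4-dien-1-ol | I/C=C/C(C)=C/CO | intermediate
30 | (2E,4E,6E,8E)-3,8-dimethyldeca-2,4,6,8-tetraene-1,10-diol | OC/C=C(C)/C=C/C=C/C(C)=C/CO | intermediate
31 | (2E,4E,6E,8E)-3,8-dimethyldeca-2,4,6,8-tetraenedial | O=C/C=C(C)/C=C/C=C/C(C)=C/C=O | intermediate
32 | ring A ylide from 15 | CC1=CCCC(C)(C)\C1=C/C=C(C)/[CH-][P+](c1ccccc1)(c1ccccc1)c1ccccc1 | intermediate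
33 | (2E,4E,6E,8E,10E,12E,14E)-3,8,12-trimethyl-14-(2,6,6-trimethylcyclohex-2-en-1-ylidene)tetradeca-2,4,6,8,10,12-hexaenal | CC1=CCCC(C)(C)\C1=C/C=C(C)/C=C/C=C(C)/C=C/C=C/C(C)=C/C=O | intermediate
34 | ring B ylide from 26 | [CH-](/C(C)=C/C=C1\[C@@H](C)CCCC1(C)C)[P+](c1ccccc1)(c1ccccc1)c1ccccc1 | intermediate
35 | 10Z isomer of 36 | CC1=CCCC(C)(C)\C1=C/C=C(C)/C=C/C=C(C)/C=C/C=C/C(C)=C/C=C\C(C)=C\C=C1/[C@@H](C)CCCC1(C)C | intermediate
36 | (5S,6E,6'E)-4',5-retro-β,β-carotene, all-E | CC1=CCCC(C)(C)\C1=C/C=C(C)/C=C/C=C(C)/C=C/C=C/C(C)=C/C=C/C(C)=C/C=C1\[C@@H](C)CCCC1(C)C | target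

**Summary**

Total step count: 20. Longest linear sequence: 7 steps (steps 1, 2, 4, 7, 8, 19, 20; the ring B branch, steps 9–14 and 20, is equally long).

**Steps most likely to fail**

Step 7. The catalyst may add oxidatively to the vinyl bromide before the allylic carbonate is consumed, which would couple the zinc reagent at the wrong carbon. The zinc reagent may also be lost by protonolysis, or the vinyl bromide may be reduced before it cyclises. The fallback gives up the annulation and takes ring A from a ring ketone by known chemistry. It sets out from 22: the lithium acetylide 23 is added to purchased 2,6,6-trimethylcyclohex-2-en-1-one F1 (THF, −78 °C) to give 2,6,6-trimethyl-1-(3-methylbut-3-en-1-yn-1-yl)cyclohex-2-en-1-ol F2. LiAlH4 in THF reduces the alkyne to 2,6,6-trimethyl-1-[(1E)-3-methylbuta-1,3-dien-1-yl]cyclohex-2-en-1-ol F3. PPh3·HBr then ionises F3, and phosphine capture at the primary terminus returns to the route at 15.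

Step 14. The allylic cation may lose the proton on C5 and be re-protonated, which would erode the configuration at C5; elimination to a hydrocarbon may also outrun phosphine capture. The fallback avoids the free cation and sets out from 25. O3ReOSiPh3 (cat., Et2O, −50 → 0 °C) should move the hydroxyl group by two successive 1,3-transpositions to the conjugated primary position, giving (2E,4E)-2-methyl-4-[(6S)-2,2,6-trimethylcyclohexylidene]but-2-en-1-ol F4. An Appel reaction (CBr4, PPh3, CH2Cl2, 0 °C) gives (6S)-1-[(2E)-4-bromo-3-methylbut-2-en-1-ylidene]-2,2,6-trimethylcyclohexane F5. SN2 displacement with PPh3 in toluene returns to the route at 26.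

Step 19. The dialdehyde may be olefinated twice, and protons may shuffle along the delocalised ylide before it reacts. The fallback builds the same aldehyde without a statistical step and sets out from 28, using 29 as well. MnO2 in CH2Cl2 oxidises 28 to (2E,4E)-3-methyl-5-(tributylstannyl)penta-2,4-dienal F6 and 29 to (2E,4E)-5-iodo-3-methylpenta-2,4-dienal F7. Ylide 32 (from 15) reacts with F6 in a Wittig reaction to give tributyl[(1E,3E,5E,7E)-3,7-dimethyl-9-(2,6,6-trimethylcyclohex-2-en-1-ylidene)nona-1,3,5,7-tetraen-1-yl]stannane F8. Stille coupling of F8 with F7 (Pd2(dba)3, AsPh3, NMP, 25 °C) forms the C15'–C15 bond and returns to the route at 33.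

Further compounds
F1 | step 7 | 2,6,6-trimethylcyclohex-2-en-1-one (purchased) | CC1=CCCC(C)(C)C1=O
F2 | step 7 | 2,6,6-trimethyl-1-(3-methylbut-3-en-1-yn-1-yl)cyclohex-2-en-1-ol | C=C(C)C#CC1(O)C(C)=CCCC1(C)C
F3 | step 7 | 2,6,6-trimethyl-1-[(1E)-3-methylbuta-1,3-dien-1-yl]cyclohex-2-en-1-ol | C=C(C)/C=C/C1(O)C(C)=CCCC1(C)C
F4 | step 14 | (2E,4E)-2-methyl-4-[(6S)-2,2,6-trimethylcyclohexylidene]but-2-en-1-ol | OC/C(C)=C/C=C1\[C@@H](C)CCCC1(C)C
F5 | step 14 | (6S)-1-[(2E)-4-bromo-3-methylbut-2-en-1-ylidene]-2,2,6-trimethylcyclohexane | BrC/C(C)=C/C=C1\[C@@H](C)CCCC1(C)C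
F6 | step 19 | (2E,4E)-3-methyl-5-(tributylstannyl)penta-2,4-dienal | O=C/C=C(C)/C=C/[Sn](CCCC)(CCCC)CCCC
F7 | step 19 | (2E,4E)-5-iodo-3-methylpenta-2,4-dienal | O=C/C=C(C)/C=C/I
F8 | step 19 | tributyl[(1E,3E,5E,7E)-3,7-dimethyl-9-(2,6,6-trimethylcyclohex-2-en-1-ylidene)nona-1,3,5,7-tetraen-1-yl]stannane | CC1=CCCC(C)(C)\C1=C/C=C(C)/C=C/C=C(C)/C=C/[Sn](CCCC)(CCCC)CCCC
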